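The earlier runs and the new flask come from a simulation on assumed constants; noise was put on by code.

**Gas loads.** Your decisive number is 5.89: Π, the amount converted in the flask at the asked conversion divided by the saturation concentration of gas. Π above 1 means that gas must keep crossing into solution during the run.

| flask | left-handed substrate | right-handed substrate | gas | catalyst | remark |
|---|---|---|---|---|---|
| midnight | 0.14 M | 0.14 M | 19 mM (held) | 0.16 mol% | run made earlier |
| winter | 0.21 M | 0.21 M | 19 mM (held) | 0.16 mol% | run made earlier |
| dusk | 0.28 M | 0.28 M | 19 mM (held) | 0.32 mol% | run made earlier |
| flask | 0.28 M | 0.28 M | 19 mM (held) | 0.16 mol% |  |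

- midnight (time / min: left-handed product / %): 25.0: 49.7; 50.0: 49.7; 80.0: 50.7; 90.0: 50.1
- winter (time / min: left-handed product / %): 8.00: 30.1; 20.0: 49.8; 40.0: 50.1; 90.0: 51.4
- dusk (time / min: left-handed product / %): 25.0: 50.3; 50.0: 50.7; 80.0: 50.5; 90.0: 50.3

(scatter of a reading: 0.5 percentage points)

- catalyst is single-handed; left-handed substrate and right-handed substrate are mirror images of each other, charged as a racemate, each of them at the stated concentration
- the analysis behind the earlier runs scatters by 0.5 percentage points, standard deviation
- at the start none of the gas is in solution

- apparent order in catalyst when 20% of the left-handed substrate and right-handed substrate together are converted (percent change of the rate of making left-handed product for one percent more catalyst charged)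

**Reading it.** The same fold on the winter run's first reading gives Π_w = 6.65 by 8.00 min. The crossing constant k is therefore at least 0.832 min⁻¹. If catalyst and substrate enter the rate as a product, in series with the crossing, their orders are equal. Both then equal the dissolved gas as a fraction of saturation. The winter rate barely fell as substrate went, so my own reckoning puts the order below 0.5. One number wasn't enough, though: Π holds no k.

**The forecast.** It says 0.5, within 0.05 to 1: “I expect a mixed value, weakly determined”. My reckoning lies lower.

**The flask.** The simulation gives 0.11.

    partner + catalyst + right-handed substrate → catalyst + right-handed product (k = 25.0 L² mol⁻² s⁻¹)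
    partner + catalyst + left-handed substrate → catalyst + left-handed product (k = 2900 L² mol⁻² s⁻¹)
    gas ⇌ partner, rate k3*(csat - [partner]) (kL = 0.0190 s⁻¹)
    2 catalyst ⇌ resting dimer, settled at all times (K = 3300 L mol⁻¹)

**Crossing time.** At full pace, with k = 0.019 s⁻¹, the flask's Π loads need 5.17 min, less than the 0.102 h the flask takes to the asked conversion, so conversion drew gas on average at 84.9% of full pace. The same comparison on the winter run's reading gives 72.9% of full pace by 8.00 min.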